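**Plan**

1. Labels: ring B = B1 (ether carbon), B2 (OH), B3, B4 (OH), B5, B6 (chain carbon); chain = C1 (on B6) to C14 (on ring A). Enabling feature: B1–B6 carries oxygen at B2 and B4 and the alkyl chain at B6, so it is the aromatised form of a 1-aryloxy-2,4,6-triketone, which is a ring-opened 2-(aryloxymethyl)-6-alkyl-4-pyrone; the crowded ether carbon B1 can therefore begin as an sp3 OCH2 group.
2. Retrosynthetic cuts, in order: B1–B6 (ring B opened to a 4-pyrone inside a 22-membered pyranophane); the ring A O–B1 ether bond; the C–Br bond at B1 and C1–C2 (both pyrone side chains come from the methyl groups of 2,6-dimethyl-4-pyrone); C13=C14.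
3. Forward: the C2–C14 chain is grown on ring A (Wittig, hydrogenation, iodination) and joined to one pyrone methyl group (C1–C2); the other methyl group is brominated, ring A is demethylated, and O-alkylation closes the 22-membered pyranophane.
4. Last, hot hydroxide opens the pyrone and the triketone refolds by B1–B6 aldol addition and aromatisation, so ring B arises at the very end and the macrocycle contracts to 20 members.
5. Stereochemistry: the target has no stereocentre and no stereogenic double bond; the Wittig alkene geometry and the two sp3 centres of the aldol intermediate are erased.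

Key step: step 9

Remark: alkoxides, phenoxides, enolates and aryl borates that arise in the steps and fallbacks are ionised or masked forms of the listed compounds and are not counted separately; in step 9 the oxygen of the added water is retained (at B2) only if hydroxide opens the pyrone at the carbon that becomes B2, whereas attack at the carbon that becomes B6 returns it as the water lost on aromatisation.

**Route**

Step 1
Reactants: 1 12-bromododecan-1-ol
Product: 2 (12-hydroxydodecyl)triphenylphosphonium bromide
Conditions: PPh3, MeCN, reflux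
Reagents that add atoms: triphenylphosphine, c1ccc(cc1)P(c1ccccc1)c1ccccc1
Why: SN2 quaternisation of triphenylphosphine by the primary bromide (phosphonium salt formation) should proceed cleanly in hot acetonitrile and leaves the remote hydroxyl untouched.

Step 2
Reactants: 2 (12-hydroxydodecyl)triphenylphosphonium bromide; 3 3,5-dimethoxybenzaldehyde
Product: 5 13-(3,5-dimethoxyphenyl)tridec-12-en-1-ol (Z/E mixture), via sodium ylide alkoxide 4 (not isolated)
Conditions: NaN(SiMe3)2 (2.1 equiv), THF, 0 °C; 3, −78 °C to rt; H2O
Reagents that add atoms: none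
Why: Wittig olefination, in which two equivalents of amide base turn 2 into the alkoxide of a non-stabilised ylide that condenses with the non-enolisable aldehyde 3; the alkene geometry is of no consequence because step 3 saturates it.

Step 3
Reactants: 5 13-(3,5-dimethoxyphenyl)tridec-12-en-1-ol
Product: 6 13-(3,5-dimethoxyphenyl)tridecan-1-ol
Conditions: H2 (1 atm), 10% Pd/C, EtOAc, rt
Reagents that add atoms: none
Why: Heterogeneous catalytic hydrogenation saturates the styrene-type alkene under conditions that touch neither the aryl methyl ethers nor the primary alcohol.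

Step 4
Reactants: 6 13-(3,5-dimethoxyphenyl)tridecan-1-ol
Product: 7 1-(13-iodotridecyl)-3,5-dimethoxybenzene
Conditions: I2, PPh3, imidazole, CH2Cl2, 0 °C to rt
Reagents that add atoms: iodine, II
Why: Appel-type iodination (Garegg–Samuelsson conditions) converts the primary alcohol, by SN2 displacement of its oxyphosphonium ion, into the iodide needed for the C1–C2 bond.

Step 5
Reactants: 8 2,6-dimethyl-4H-pyran-4-one (2.5 equiv); 7 1-(13-iodotridecyl)-3,5-dimethoxybenzene
Product: 10 2-[14-(3,5-dimethoxyphenyl)tetradecyl]-6-methyl-4H-pyran-4-one, via lithium dienolate 9 (not isolated)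
Conditions: LiN(SiMe3)2 (2.5 equiv), THF, −78 °C; 7, DMPU, −78 to −20 °C
Reagents that add atoms: none
Why: Lateral metalation of a methyl group of the symmetric 4-pyrone gives a dienolate that is alkylated at its exocyclic carbon (SN2, restoring the pyrone) to form C1–C2, and the excess of 8 keeps proton transfer to the product and a second alkylation in check.

Step 6
Reactants: 10 2-[14-(3,5-dimethoxyphenyl)tetradecyl]-6-methyl-4H-pyran-4-one
Product: 12 2-(bromomethyl)-6-[14-(3,5-dimethoxyphenyl)tetradecyl]-4H-pyran-4-one, via lithium dienolate 11 (not isolated)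
Conditions: LiN(SiMe3)2 (1.05 equiv), THF, −78 °C; cannulation into BrCl2CCCl2Br (1.5 equiv), THF, −78 °C
Reagents that add atoms: 1,2-dibromo-1,1,2,2-tetrachloroethane, ClC(Cl)(Br)C(Cl)(Cl)Br
Why: Kinetic lateral deprotonation should occur at the methyl group (less hindered and more acidic than the chain methylene C1), and the dienolate is brominated at its exocyclic carbon by halogen transfer from the polyhaloalkane (vinylogous enolate α-halogenation), inverse addition limiting proton exchange with the product and dibromination.

Step 7
Reactants: 12 2-(bromomethyl)-6-[14-(3,5-dimethoxyphenyl)tetradecyl]-4H-pyran-4-one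
Product: 13 2-(bromomethyl)-6-[14-(3,5-dihydroxyphenyl)tetradecyl]-4H-pyran-4-one
Conditions: BBr3 (5 equiv), CH2Cl2, −78 °C to rt; ice–water
Reagents that add atoms: none
Why: Lewis-acid ether cleavage with BBr3 frees both ring A phenols; the pyrone only forms a reversible carbonyl complex and, bromide being the only halide present, the bromomethyl group cannot be scrambled.

Step 8
Reactants: 13 2-(bromomethyl)-6-[14-(3,5-dihydroxyphenyl)tetradecyl]-4H-pyran-4-one
Product: 14 22-membered 4-pyranophane with free ring A phenol
Conditions: Cs2CO3 (3 equiv), DMF, 40 °C, syringe-pump addition of 13 (final 1 mM)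
Reagents that add atoms: none
Why: Intramolecular Williamson etherification, in which either of the two equivalent caesium phenoxides displaces the activated primary bromide (SN2) to make the O–B1 bond, slow addition at high dilution favouring the 22-membered ring over oligomers.

Step 9
Reactants: 14 22-membered 4-pyranophane with free ring A phenol
Product: 17 CNP0173380.0 (20-membered 4-aryloxy-5-alkylresorcinol macrocycle), via macrocyclic triketone 15 (not isolated), via bicyclic ketol 16 (not isolated)
Conditions: 2 M KOH, EtOH–H2O 1:1 (degassed), Ar, 80 °C; 2 M HCl, 0 °C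
Reagents that add atoms: water, O
Why: Proposed new method: hydroxide adds to C2 or C6 of the 4-pyrone (oxa-Michael addition) and cleavage of the ring C–O bond gives, from either mode of attack, the same enolised 24-membered 1-aryloxy-2,4,6-triketone 15, whose carbanion at B1 (stabilised by the B2 carbonyl and inductively by the aryloxy oxygen) adds to the B6 ketone; ketol 16 then loses water across B1–B6 and enolises at B2 and B4, and this aromatisation makes the sequence irreversible. The closest known reaction type is the alkali-induced ring transformation of 2,6-dialkyl-4-pyrones through 1,3,5-triketones into 5-alkylresorcinols (2,6-dimethyl-4-pyrone to orcinol), which has not been shown with an oxygen substituent on the nucleophilic carbon or across a macrocycle. Ring B closes by a transannular 6-(enolendo)-exo-trig aldol addition that forms B1–B6, and the macrocycle thereby contracts from 22 to 20 members. No stereocentre survives, since the two sp3 centres of 16 are erased on aromatisation. The step needs the fold B1-onto-B6 to win over C1-onto-B2: the aryloxymethylene is expected to be the more acidic terminal methylene and its second proton should speed the E1cB dehydration of 16, while the reversibility of both aldol additions lets the faster-dehydrating ketol drain the equilibrium; this preference remains to be verified. Oxygen is excluded because the product is an oxidation-prone hydroxyquinol aryl ether.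

**Compound list**

1 | 12-bromododecan-1-ol | OCCCCCCCCCCCCBr | starting material
2 | (12-hydroxydodecyl)triphenylphosphonium bromide | OCCCCCCCCCCCC[P+](c1ccccc1)(c1ccccc1)c1ccccc1.[Br-] | intermediate
3 | 3,5-dimethoxybenzaldehyde | COc1cc(C=O)cc(OC)c1 | starting material
4 | sodium 12-(triphenylphosphoranylidene)dodecan-1-olate (ylide alkoxide, not isolated) | [Na+].[O-]CCCCCCCCCCCC=P(c1ccccc1)(c1ccccc1)c1ccccc1 | intermediate
5 | 13-(3,5-dimethoxyphenyl)tridec-12-en-1-ol, Z/E mixture (geometry not defined) | COc1cc(C=CCCCCCCCCCCCO)cc(OC)c1 | intermediate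
6 | 13-(3,5-dimethoxyphenyl)tridecan-1-ol | COc1cc(CCCCCCCCCCCCCO)cc(OC)c1 | intermediate
7 | 1-(13-iodotridecyl)-3,5-dimethoxybenzene | COc1cc(CCCCCCCCCCCCCI)cc(OC)c1 | intermediate
8 | 2,6-dimethyl-4H-pyran-4-one | Cc1cc(=O)cc(C)o1 | starting material
9 | lithium 6-methyl-2-methylidene-2H-pyran-4-olate (not isolated) | [Li+].[O-]C1=CC(=C)OC(C)=C1 | intermediate
10 | 2-[14-(3,5-dimethoxyphenyl)tetradecyl]-6-methyl-4H-pyran-4-one | COc1cc(CCCCCCCCCCCCCCc2cc(=O)cc(C)o2)cc(OC)c1 | intermediate
11 | lithium 6-[14-(3,5-dimethoxyphenyl)tetradecyl]-2-methylidene-2H-pyran-4-olate (not isolated) | [Li+].[O-]C1=CC(=C)OC(CCCCCCCCCCCCCCc2cc(OC)cc(OC)c2)=C1 | intermediate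
12 | 2-(bromomethyl)-6-[14-(3,5-dimethoxyphenyl)tetradecyl]-4H-pyran-4-one | COc1cc(CCCCCCCCCCCCCCc2cc(=O)cc(CBr)o2)cc(OC)c1 | intermediate
13 | 2-(bromomethyl)-6-[14-(3,5-dihydroxyphenyl)tetradecyl]-4H-pyran-4-one | Oc1cc(O)cc(CCCCCCCCCCCCCCc2cc(=O)cc(CBr)o2)c1 | intermediate
14 | 22-membered 4-pyranophane: 2-(aryloxymethyl)-6-alkyl-4H-pyran-4-one whose C6 is joined by a tetradecane-1,14-diyl chain to C5 of the 3-hydroxyphenoxy ring that is bonded through oxygen to the pyrone 2-methylene | Oc1cc2cc(c1)OCc1cc(=O)cc(o1)CCCCCCCCCCCCCC2 | intermediate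
15 | 24-membered 1-aryloxy-2,4,6-triketone, the ring-opened form of 14 with carbonyls at B2, B4 and B6 (keto form drawn; present as enolates; not isolated) | Oc1cc2cc(c1)OCC(=O)CC(=O)CC(=O)CCCCCCCCCCCCCC2 | intermediate
16 | bicyclic ketol: 4-aryloxy-5-hydroxy-5-alkylcyclohexane-1,3-dione bridged by the C14 chain (B1–B6 formed; both sp3 centres of undefined configuration, erased in the next event; not isolated) | Oc1cc2cc(c1)OC1C(=O)CC(=O)CC1(O)CCCCCCCCCCCCCC2 | intermediate
17 | CNP0173380.0: ring B (4-aryloxy-5-alkylbenzene-1,3-diol) joined to ring A (5-alkyl-3-hydroxyphenyl) by the diaryl ether oxygen and a tetradecane-1,14-diyl chain, 20-membered macrocycle | Oc1cc2cc(c1)Oc1c(O)cc(O)cc1CCCCCCCCCCCCCC2 | target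

**Totals**

Total step count: 9. Longest linear sequence: 9 steps (1 to 17, with 3 and 8 added as purchased materials).

**Steps most likely to fail**

1. Step 9 (carries the label). The triketone may fold the other way (chain methylene C1 adding to the B2 carbonyl), hydroxide may fragment the triketone by retro-Claisen cleavage, or the electron-rich product may be oxidised during the hot basic phase. The fallback uses known chemistry, sets out from alcohol 6 and comes back at target 17; ring B is brought in ready-made and the hindered diaryl ether is made by a formyl-activated Ullmann coupling. NaSEt in hot DMF removes one methyl group of 6 (the phenoxide formed protects the second ether) to give 3-(13-hydroxytridecyl)-5-methoxyphenol F1. CuI, picolinic acid and K3PO4 in DMSO couple the phenol of F1 (the aliphatic alcohol is not arylated under these conditions) with purchased 2-bromo-3,5-dimethoxybenzaldehyde (COc1cc(C=O)c(Br)c(OC)c1) to 2-[3-(13-hydroxytridecyl)-5-methoxyphenoxy]-3,5-dimethoxybenzaldehyde F2. I2, PPh3 and imidazole in CH2Cl2, conditions that leave the aldehyde alone, convert the primary alcohol into 2-[3-(13-iodotridecyl)-5-methoxyphenoxy]-3,5-dimethoxybenzaldehyde F3, and PPh3 in MeCN gives {13-[3-(2-formyl-4,6-dimethoxyphenoxy)-5-methoxyphenyl]tridecyl}triphenylphosphonium iodide F4. Slow addition of F4 to KOtBu in THF at high dilution generates the corresponding phosphorus ylide F5 (not isolated), which closes the 20-membered ring on the aldehyde by an intramolecular Wittig reaction to the C1=C2-dehydro tri-O-methyl ether of the target F6 (Z/E mixture). Hydrogenation over Pd/C gives the tri-O-methyl ether of the target F7, and BBr3 in CH2Cl2 frees the three phenols to give 17.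

2. Step 6. Deprotonation may compete at the chain methylene C1, bromine may be transferred to a ring carbon of the dienolate, and proton exchange between dienolate and product may lead on to dibromination. The fallback sets out from 10 and comes back at 12; it replaces kinetic deprotonation and halogen transfer by a reversible condensation followed by oxidative cleavage. NaOEt in dry EtOH condenses the methyl group of 10 with benzaldehyde (the methylene would give a more hindered trisubstituted alkene) to 2-[14-(3,5-dimethoxyphenyl)tetradecyl]-6-[(E)-2-phenylethenyl]-4H-pyran-4-one F8. Lemieux–Johnson cleavage (catalytic OsO4, NaIO4, 2,6-lutidine, dioxane–water) of the styryl double bond gives 6-[14-(3,5-dimethoxyphenyl)tetradecyl]-4-oxo-4H-pyran-2-carbaldehyde F9. NaBH4 in MeOH at 0 °C reduces the aldehyde to 2-[14-(3,5-dimethoxyphenyl)tetradecyl]-6-(hydroxymethyl)-4H-pyran-4-one F10, and CBr4/PPh3 gives 12.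

3. Step 5. The SN2 reaction of the lithium dienolate with an unactivated long-chain iodide is slow, so self-condensation of the pyrone (dienolate adding to neutral pyrone) and a second alkylation after proton transfer may take over. The fallback sets out from 6 (with 8) and comes back at 10; it uses the faster carbonyl addition of the same dienolate. Dess–Martin periodinane oxidises 6 to 13-(3,5-dimethoxyphenyl)tridecanal F11. Lithium dienolate 9 (from 8 and LiN(SiMe3)2, THF, −78 °C) adds to F11 in a vinylogous aldol reaction to give racemic 2-[14-(3,5-dimethoxyphenyl)-2-hydroxytetradecyl]-6-methyl-4H-pyran-4-one F12. MsCl with excess Et3N converts F12 into racemic 14-(3,5-dimethoxyphenyl)-1-(6-methyl-4-oxo-4H-pyran-2-yl)tetradecan-2-yl methanesulfonate F13 (not isolated), which eliminates in the same flask to 2-[(1E)-14-(3,5-dimethoxyphenyl)tetradec-1-en-1-yl]-6-methyl-4H-pyran-4-one F14, and hydrogenation over Pd/C at 1 atm, stopped after one equivalent of H2, saturates the side-chain alkene to give 10.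

Further compounds
F1 | step 9 | 3-(13-hydroxytridecyl)-5-methoxyphenol | COc1cc(O)cc(CCCCCCCCCCCCCO)c1
F2 | step 9 | 2-[3-(13-hydroxytridecyl)-5-methoxyphenoxy]-3,5-dimethoxybenzaldehyde | COc1cc(Oc2c(C=O)cc(OC)cc2OC)cc(CCCCCCCCCCCCCO)c1
F3 | step 9 | 2-[3-(13-iodotridecyl)-5-methoxyphenoxy]-3,5-dimethoxybenzaldehyde | COc1cc(Oc2c(C=O)cc(OC)cc2OC)cc(CCCCCCCCCCCCCI)c1
F4 | step 9 | {13-[3-(2-formyl-4,6-dimethoxyphenoxy)-5-methoxyphenyl]tridecyl}triphenylphosphonium iodide | COc1cc(Oc2c(C=O)cc(OC)cc2OC)cc(CCCCCCCCCCCCC[P+](c2ccccc2)(c2ccccc2)c2ccccc2)c1.[I-]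
F5 | step 9 | phosphorus ylide of F4 (not isolated) | COc1cc(Oc2c(C=O)cc(OC)cc2OC)cc(CCCCCCCCCCCCC=P(c2ccccc2)(c2ccccc2)c2ccccc2)c1
F6 | step 9 | C1=C2-dehydro tri-O-methyl ether of the target, Z/E mixture (geometry not defined) | COc1cc2cc(c1)Oc1c(OC)cc(OC)cc1C=CCCCCCCCCCCCC2
F7 | step 9 | tri-O-methyl ether of the target | COc1cc2cc(c1)Oc1c(OC)cc(OC)cc1CCCCCCCCCCCCCC2
F8 | step 6 | 2-[14-(3,5-dimethoxyphenyl)tetradecyl]-6-[(E)-2-phenylethenyl]-4H-pyran-4-one | COc1cc(CCCCCCCCCCCCCCc2cc(=O)cc(/C=C/c3ccccc3)o2)cc(OC)c1
F9 | step 6 | 6-[14-(3,5-dimethoxyphenyl)tetradecyl]-4-oxo-4H-pyran-2-carbaldehyde | COc1cc(CCCCCCCCCCCCCCc2cc(=O)cc(C=O)o2)cc(OC)c1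
F10 | step 6 | 2-[14-(3,5-dimethoxyphenyl)tetradecyl]-6-(hydroxymethyl)-4H-pyran-4-one | COc1cc(CCCCCCCCCCCCCCc2cc(=O)cc(CO)o2)cc(OC)c1
F11 | step 5 | 13-(3,5-dimethoxyphenyl)tridecanal | COc1cc(CCCCCCCCCCCCC=O)cc(OC)c1
F12 | step 5 | 2-[14-(3,5-dimethoxyphenyl)-2-hydroxytetradecyl]-6-methyl-4H-pyran-4-one (racemic) | COc1cc(CCCCCCCCCCCCC(O)Cc2cc(=O)cc(C)o2)cc(OC)c1
F13 | step 5 | 14-(3,5-dimethoxyphenyl)-1-(6-methyl-4-oxo-4H-pyran-2-yl)tetradecan-2-yl methanesulfonate (racemic, not isolated) | COc1cc(CCCCCCCCCCCCC(OS(C)(=O)=O)Cc2cc(=O)cc(C)o2)cc(OC)c1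
F14 | step 5 | 2-[(1E)-14-(3,5-dimethoxyphenyl)tetradec-1-en-1-yl]-6-methyl-4H-pyran-4-one | COc1cc(CCCCCCCCCCCC/C=C/c2cc(=O)cc(C)o2)cc(OC)c1
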